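**Retrosynthetic overview**
1. The target is the C3–O ester of (+)-catechin (1). The flavan is used as its 5,7,3',4'-tetra-O-benzyl ether (2), so C2 and C3 are bought.
2. The side chain is cut at C4–C5 of the pentanoate into benzylic chloride 3 and methyl (S)-glycidate 4. Cu-catalysed epoxide opening via Grignard reagent 5 gives hydroxy ester 6, which carries the bought carbinol centre.
3. Key disconnection: the ester C–O bond and the C2–C3 bond of the pentanoate are made together. Wolff rearrangement of diazoketone 10 (from 6 via 7, 8, 9), a [1,2]-sigmatropic shift with retention, gives ketene 11, which is trapped by the C3–OH of 2 to give 12.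
4. Global hydrogenolysis of seven benzyl ethers gives 13.
5. Ring order: no ring is built. Rings A, B and C arrive intact in 1 and ring D in 3.

Assumption: the SMILES is taken as authoritative, i.e. flavan (2R,3S) [the (+)-catechin configuration] and side-chain carbinol (S); 3 and 4 are treated as catalogue items.

**Step 1**
Reactants: 1 (+)-catechin [(2R,3S)-2-(3,4-dihydroxyphenyl)chromane-3,5,7-triol]
Product: 2 5,7,3',4'-tetra-O-benzyl-(+)-catechin
Conditions: BnBr (4.4 equiv), K2CO3, DMF, 0 °C → rt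
Reagents that add atoms: benzyl bromide, BrCc1ccccc1
Why: Williamson etherification in which carbonate deprotonates only the four phenols (pKa about 10) and not the secondary C3–OH, and C2/C3 are untouched below room temperature.

**Step 2**
Reactants: 3 3,4-bis(benzyloxy)benzyl chloride; 4 methyl (S)-glycidate [methyl (2S)-oxirane-2-carboxylate]
Product: 6 methyl (2S)-4-[3,4-bis(benzyloxy)phenyl]-2-hydroxybutanoate, via benzylic Grignard reagent 5 (not isolated)
Conditions: Mg, THF, 0 °C (slow addition of 3); then 4, CuI (10 mol %), THF, −40 → −20 °C; cold 1 M HCl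
Reagents that add atoms: none
Why: Cu-catalysed SN2 opening of the epoxide CH2 by the Grignard reagent outruns addition to the ester at low temperature, and the stereocentre of 4 is not a reacting atom, so (S) is carried over unchanged.

**Step 3**
Reactants: 6 methyl (2S)-4-[3,4-bis(benzyloxy)phenyl]-2-hydroxybutanoate
Product: 7 methyl (2S)-2-(benzyloxy)-4-[3,4-bis(benzyloxy)phenyl]butanoate
Conditions: BnBr, Ag2O, CH2Cl2, 4 Å sieves, rt, dark
Reagents that add atoms: benzyl bromide, BrCc1ccccc1
Why: Ag2O-mediated Williamson (Purdie-type) benzylation is non-enolising, so the α-hydroxy ester is etherified without racemisation.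

**Step 4**
Reactants: 7 methyl (2S)-2-(benzyloxy)-4-[3,4-bis(benzyloxy)phenyl]butanoate
Product: 8 (2S)-2-(benzyloxy)-4-[3,4-bis(benzyloxy)phenyl]butanoic acid
Conditions: LiOH·H2O, THF/H2O 3:1, 0 °C → rt; then 1 M HCl to pH 3
Reagents that add atoms: lithium hydroxide, [Li+].[OH-]
Why: Ester saponification (BAc2) at 0 °C is much faster than enolisation of the α-alkoxy ester, so the stereocentre is preserved.

**Step 5**
Reactants: 8 (2S)-2-(benzyloxy)-4-[3,4-bis(benzyloxy)phenyl]butanoic acid
Product: 10 (3S)-3-(benzyloxy)-5-[3,4-bis(benzyloxy)phenyl]-1-diazopentan-2-one, via acid chloride 9 (not isolated)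
Conditions: (COCl)2, DMF (cat.), CH2Cl2, 0 °C → rt, evaporate; then CH2N2 (3 equiv), Et2O, 0 °C
Reagents that add atoms: diazomethane, C=[N+]=[N-]
Why: First stage of the Arndt–Eistert sequence (C-acylation of diazomethane), where excess CH2N2 instead of an amine scavenges HCl so no alkoxyketene forms and the α-centre does not racemise.

**Step 6**
Reactants: 10 (3S)-3-(benzyloxy)-5-[3,4-bis(benzyloxy)phenyl]-1-diazopentan-2-one (1.3 equiv); 2 5,7,3',4'-tetra-O-benzyl-(+)-catechin
Product: 12 5,7,3',4'-tetra-O-benzyl-(+)-catechin 3-O-[(3S)-3-(benzyloxy)-5-[3,4-bis(benzyloxy)phenyl]pentanoate], via ketene 11 (not isolated)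
Conditions: PhCO2Ag (10 mol %), Et3N (3 equiv), THF, −25 °C → rt, dark, slow addition of 10
Reagents that add atoms: none
Why: Wolff rearrangement, in which loss of N2 is coupled to a [1,2]-sigmatropic shift of the benzyloxy-bearing carbon with retention of configuration, forms the C2–C3 bond and a ketene that the C3–OH of 2 adds to under amine catalysis, giving the ester in the same flask.

**Step 7**
Reactants: 12 5,7,3',4'-tetra-O-benzyl-(+)-catechin 3-O-[(3S)-3-(benzyloxy)-5-[3,4-bis(benzyloxy)phenyl]pentanoate]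
Product: 13 phylloflavan
Conditions: H2 (1 atm), Pd(OH)2/C, THF/MeOH 1:1, rt, then filtration under argon
Reagents that add atoms: none
Why: Catalytic hydrogenolysis removes all seven O-benzyl groups (six aryl, one secondary alkyl) under neutral conditions that leave the ester, the pyran ring and all three stereocentres untouched, as is standard for benzylated catechin esters.

**Compound list**
1 | (+)-catechin, (2R,3S)-2-(3,4-dihydroxyphenyl)chromane-3,5,7-triol | O[C@H]1Cc2c(O)cc(O)cc2O[C@@H]1c1ccc(O)c(O)c1 | starting material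
2 | 5,7,3',4'-tetra-O-benzyl-(+)-catechin, (2R,3S)-5,7-bis(benzyloxy)-2-[3,4-bis(benzyloxy)phenyl]chroman-3-ol | O[C@H]1Cc2c(OCc3ccccc3)cc(OCc3ccccc3)cc2O[C@@H]1c1ccc(OCc2ccccc2)c(OCc2ccccc2)c1 | intermediate
3 | 3,4-bis(benzyloxy)benzyl chloride | ClCc1ccc(OCc2ccccc2)c(OCc2ccccc2)c1 | starting material
4 | methyl (S)-glycidate, methyl (2S)-oxirane-2-carboxylate | COC(=O)[C@@H]1CO1 | starting material
5 | [3,4-bis(benzyloxy)benzyl]magnesium chloride | Cl[Mg]Cc1ccc(OCc2ccccc2)c(OCc2ccccc2)c1 | intermediate (not isolated)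
6 | methyl (2S)-4-[3,4-bis(benzyloxy)phenyl]-2-hydroxybutanoate | COC(=O)[C@@H](O)CCc1ccc(OCc2ccccc2)c(OCc2ccccc2)c1 | intermediate
7 | methyl (2S)-2-(benzyloxy)-4-[3,4-bis(benzyloxy)phenyl]butanoate | COC(=O)[C@@H](OCc1ccccc1)CCc1ccc(OCc2ccccc2)c(OCc2ccccc2)c1 | intermediate
8 | (2S)-2-(benzyloxy)-4-[3,4-bis(benzyloxy)phenyl]butanoic acid | OC(=O)[C@@H](OCc1ccccc1)CCc1ccc(OCc2ccccc2)c(OCc2ccccc2)c1 | intermediate
9 | (2S)-2-(benzyloxy)-4-[3,4-bis(benzyloxy)phenyl]butanoyl chloride | ClC(=O)[C@@H](OCc1ccccc1)CCc1ccc(OCc2ccccc2)c(OCc2ccccc2)c1 | intermediate (not isolated)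
10 | (3S)-3-(benzyloxy)-5-[3,4-bis(benzyloxy)phenyl]-1-diazopentan-2-one | [N-]=[N+]=CC(=O)[C@@H](OCc1ccccc1)CCc1ccc(OCc2ccccc2)c(OCc2ccccc2)c1 | intermediate
11 | (3S)-3-(benzyloxy)-5-[3,4-bis(benzyloxy)phenyl]pent-1-en-1-one (ketene) | O=C=C[C@@H](OCc1ccccc1)CCc1ccc(OCc2ccccc2)c(OCc2ccccc2)c1 | intermediate (not isolated)
12 | (2R,3S)-5,7-bis(benzyloxy)-2-[3,4-bis(benzyloxy)phenyl]chroman-3-yl (3S)-3-(benzyloxy)-5-[3,4-bis(benzyloxy)phenyl]pentanoate | O=C(C[C@@H](OCc1ccccc1)CCc1ccc(OCc2ccccc2)c(OCc2ccccc2)c1)O[C@H]1Cc2c(OCc3ccccc3)cc(OCc3ccccc3)cc2O[C@@H]1c1ccc(OCc2ccccc2)c(OCc2ccccc2)c1 | intermediate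
13 | phylloflavan, (2R,3S)-2-(3,4-dihydroxyphenyl)-5,7-dihydroxychroman-3-yl (3S)-5-(3,4-dihydroxyphenyl)-3-hydroxypentanoate | O=C(C[C@@H](O)CCc1ccc(O)c(O)c1)O[C@H]1Cc2c(O)cc(O)cc2O[C@@H]1c1ccc(O)c(O)c1 | target

**Totals**
Total steps: 7. Longest linear sequence: 6 (steps 2–7 from 3 and 4); step 1 is a one-step side branch.

**Three steps most likely to fail**

Step 6. The hindered secondary alcohol 2 must trap the ketene before it dimerises, and Ag-promoted Wolff rearrangements of α-alkoxy diazoketones can be sluggish. The fallback sets out from 10 and comes back at 12. The rearrangement is run on its own with water as the trap (Pyrex-filtered Hg lamp, or PhCO2Ag/Et3N, in THF/H2O 9:1) to give (3S)-3-(benzyloxy)-5-[3,4-bis(benzyloxy)phenyl]pentanoic acid F1. This acid is then joined to 2 by Steglich esterification (DCC, DMAP, CH2Cl2, 0 °C → rt) to give 12. The rearrangement and the esterification are thus separated and each can be optimised alone.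

Step 5. The α-benzyloxy acid chloride may partly racemise through an alkoxyketene or end as the chloromethyl ketone. The fallback sets out from 7 and comes back at 12, with no diazo compound. Kowalski ester homologation is used: CH2Br2 and lithium 2,2,6,6-tetramethylpiperidide (LiTMP) in THF at −78 °C, then LiN(SiMe3)2, then n-BuLi at −78 → 0 °C, then quench into acidic MeOH. In the carbenoid-to-ynolate rearrangement the same carbon migrates with retention, giving methyl (3S)-3-(benzyloxy)-5-[3,4-bis(benzyloxy)phenyl]pentanoate F2. Saponification (LiOH, THF/H2O) gives the acid F1, and Steglich esterification with 2 (DCC, DMAP) gives 12.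

Step 2. The electron-rich benzylic chloride may give Wurtz homocoupling during magnesium insertion, or the Grignard reagent may attack the ester of 4. The fallback sets out from 3 and comes back at 6, replacing the epoxide opening by an olefination.
- 3 and PPh3 (toluene, reflux) give [3,4-bis(benzyloxy)benzyl]triphenylphosphonium chloride F3.
- Ylide formation (n-BuLi, THF, −78 °C) and Wittig reaction with 2,3-O-isopropylidene-D-glyceraldehyde (O=C[C@H]1COC(C)(C)O1, from D-mannitol) give (4S)-4-{2-[3,4-bis(benzyloxy)phenyl]ethenyl}-2,2-dimethyl-1,3-dioxolane F4 as an E/Z mixture.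
- Diimide reduction (TsNHNH2, NaOAc, DME/H2O, reflux) saturates the alkene without touching the benzyl ethers and gives (4S)-4-{2-[3,4-bis(benzyloxy)phenyl]ethyl}-2,2-dimethyl-1,3-dioxolane F5.
- 80% aqueous AcOH at 40 °C gives (2S)-4-[3,4-bis(benzyloxy)phenyl]butane-1,2-diol F6.
- Selective oxidation of the primary alcohol (TEMPO cat., PhI(OAc)2, MeCN/H2O) gives (2S)-4-[3,4-bis(benzyloxy)phenyl]-2-hydroxybutanoic acid F7.
- Me3SiCHN2 in MeOH/toluene gives 6.

The carbinol centre is then bought in the glyceraldehyde and has the same spatial arrangement as in 6.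

**Further compounds**
F1 | step 6 | (3S)-3-(benzyloxy)-5-[3,4-bis(benzyloxy)phenyl]pentanoic acid | OC(=O)C[C@@H](OCc1ccccc1)CCc1ccc(OCc2ccccc2)c(OCc2ccccc2)c1
F2 | step 5 | methyl (3S)-3-(benzyloxy)-5-[3,4-bis(benzyloxy)phenyl]pentanoate | COC(=O)C[C@@H](OCc1ccccc1)CCc1ccc(OCc2ccccc2)c(OCc2ccccc2)c1
F3 | step 2 | [3,4-bis(benzyloxy)benzyl]triphenylphosphonium chloride | [Cl-].c1ccccc1[P+](c1ccccc1)(c1ccccc1)Cc1ccc(OCc2ccccc2)c(OCc2ccccc2)c1
F4 | step 2 | (4S)-4-{2-[3,4-bis(benzyloxy)phenyl]ethenyl}-2,2-dimethyl-1,3-dioxolane (E/Z mixture) | CC1(C)OC[C@H](C=Cc2ccc(OCc3ccccc3)c(OCc3ccccc3)c2)O1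
F5 | step 2 | (4S)-4-{2-[3,4-bis(benzyloxy)phenyl]ethyl}-2,2-dimethyl-1,3-dioxolane | CC1(C)OC[C@H](CCc2ccc(OCc3ccccc3)c(OCc3ccccc3)c2)O1
F6 | step 2 | (2S)-4-[3,4-bis(benzyloxy)phenyl]butane-1,2-diol | OC[C@@H](O)CCc1ccc(OCc2ccccc2)c(OCc2ccccc2)c1
F7 | step 2 | (2S)-4-[3,4-bis(benzyloxy)phenyl]-2-hydroxybutanoic acid | OC(=O)[C@@H](O)CCc1ccc(OCc2ccccc2)c(OCc2ccccc2)c1
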